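**Structural features**

The target is a pentacyclic sesterterpenoid acetate. Rings A (C14–C16–C17–C18–C19–C22), B (C5–C6–C7–C13–C14–C22) and C (C7–C9–C10–C11–C12–C13) form a trans-anti-trans perhydrophenanthrene. C10 is also the spiro atom of an oxolane (C10–O23–C24–C25–C27) that is bridged into a cyclohexanone (C24–C25–C27–C28–C29–C31), a 6-oxabicyclo[3.2.1]octan-3-one. There are ten stereocentres (5S,7R,10S,13R,14S,22R,24S,25R,27R,31R): C22/C14/C13/C7 are contiguous on ring B, C31–C24–C25–C27 are an all-cis contiguous run on the bridged ring, and C10 links the two halves. C7, C10 and C14 are quaternary; the axial methyls C8 and C15 are 1,3-diaxial and the C5 acetate is axial and syn to both, so it is hard to install and slow to cleave. Fragile points are the C31 centre next to the C29 ketone, the free C25 hydroxyl, the acetate, and the β-alkoxy ketone O23–C24–C31–C29=O, which resists elimination only because the alkene would lie at a bridgehead. The real difficulty is the spiro ether: C10 must carry O23 axial on ring C while the oxygenated ring brings four stereocentres of its own. The key step exploits the 1,3,5-spacing of oxygenated C5, methyl-bearing C7 and ether carbon C10 along C5–C6–C7–C9–C10, which is the pattern left when an oxocarbenium ion and two 1,1-disubstituted alkenes react in sequence and O23 ends the cascade.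

**Logic of the disconnections**

42 to 34. No skeletal bond is cut. 34 differs from 42 only in the C5 oxygen (equatorial 2-hydroxyethyl ether instead of axial acetate), the C29 oxidation level (acetate instead of ketone) and the C25 silyl ether. This puts all redox and protecting-group work after the skeleton is complete. The forward sequence must invert C5 by oxidation and α-face hydride delivery, and must treat the C29 ester differently from the buried C5 ester.

34 to 33. The bonds C5–C6, C7–C9 and C10–O23 are cut. This removes rings B and C and the oxolane together with the stereocentres C5, C7 and C10, and leaves two monocyclic halves joined by a flexible chain. The forward step needs an initiator at C5 that cannot lose the cation prematurely, two terminal methylene nucleophiles, and a C24 hydroxyl cis to the C27 side chain. In 33 the C29 acetate is trans to that chain, so in the reactive chair only C27 and C24 are axial.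

33 to 29 and 15 (through 32). The bond C10–C11 is cut at the 1,1-disubstituted alkene. This divides the molecule into a ring A half and a chiral-pool half of similar size. The forward coupling must tolerate an acetal, an acetate and silyl ethers, and must not pass through a C10 carbonyl after the union, which would put C27 at risk.

15 to 1 (through 13, 10, 7 and 6). No ring bond is cut. The carvone carbonyl carbon becomes C24, its α′-carbon C25, the enone β-carbon C29, and the acetyl methyl left after ozonolysis becomes C9. The R enantiomer of carvone is needed for this mapping. The forward steps must place the C25 oxygen cis to the isopropenyl group (against the normal sense of enolate oxidation) and must hydrate the ring alkene without touching the isopropenyl group.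

29 to 21. Only functional groups change: the carboxyl carbon C7 becomes the isopropenyl group (C8 from methyllithium, C6 by methylenation), the exocyclic alkene C22=C5 becomes the acetal, and the benzyl ether becomes the iodide. The hindered exocyclic alkene must be hydroborated while it is the only alkene, so the isopropenyl group is introduced after that step.

21 to 17 and 18 (through 19). The bond C13–C14 is cut by a retro-[3,3] shift. This reveals an achiral allylic alcohol and a simple acid, and creates the quaternary C14 and the adjacent C13 in one step. The forward rearrangement needs a defined enolate geometry (chain cis to O–B) and a chiral controller, because the allylic alcohol has no stereocentre.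

17 to 16. Reduction of the aldehyde; no demand beyond 1,2-selectivity.

**Other disconnections considered**

Alternative 1: Ring A is closed last by cutting C19–C22. In the forward step CF3SO3H protonates the 4-methylpent-3-enyl chain of bicyclic diketone A2 at C18, and the tertiary C19 cation is attacked by C22 of the C5 enol to give tricyclic diketone A1.
- In its favour: the congested C19–C22 bond is formed by a reliable cation–enol closure, and C5 emerges as a ketone.
- Against it here: the C5 ketone can enolise toward C6 and the C10 ketone toward C9 or C11, so regiocontrol is not assured. A2 already needs the C7/C13/C14 triad. After A1 the whole spiro oxabicycle with four stereocentres must still be built on the C10 ketone with no element that fixes the axial C10–O bond.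
- Comparison: structurally it forms one ring and one stereocentre where the chosen step forms three of each. Mechanistically both are cationic, but the chosen cascade uses only tertiary cations and terminal methylenes. On step economy it is better at C5, because hydride reduction of A1 would give the axial alcohol directly and the three steps of ether cleavage and oxidation would be saved. It is worse overall because the hardest part of the molecule is left to the end.

Alternative 2: The bonds O23–C24 and C24–C31 are cut. In the forward step Cu(acac)2 or Rh2(OAc)4 decomposes diazoketone A4, the ether oxygen attacks the carbenoid to give a five-membered oxonium ylide, and a [2,3]-shift of the (E)-butenyl group gives spiro oxolan-3-one A3.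
- In its favour: the conditions are neutral, the ylide route to oxolan-3-ones is well established, C24 and C31 are created together with their relative configuration fixed by the alkene geometry, and the axial C5 oxygen is already in place in A3.
- Against it here: A4 needs a tertiary allyl ether at C10 of defined configuration, made by alkylating a hindered tertiary alcohol. The face of the ylide that reacts is controlled only by the remote ring C. [1,2]-Shift, C–H insertion and cyclopropanation compete. After A3 the C27–C28 bond and the C29 carbonyl are still missing, and the C25 ketone must be reduced to the alcohol syn to the ether bridge.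
- Comparison: it is the equal of the chosen plan in setting two stereocentres in one step. It is better in that no correction at C5 is needed. It is worse in that the spiro centre and the carbocyclic bridge are made in separate operations and the all-cis C31–C24–C25–C27 run is not taken from the chiral pool. The step count would be higher.

Alternative 3: The bond C28–C29 is cut. In the forward step (Me3Si)3SiH and AIBN convert phenylseleno ester A6 into an acyl radical that adds 6-endo to C28 of the 4-methylene-oxolan-3-one; the C27 radical then takes a hydrogen atom to give diketone A5.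
- In its favour: addition of a nucleophilic acyl radical to an enone terminus is polarity-matched, the bridged ring fusion forces the C27 configuration, and the C5 acetate and the C29 ketone are already at their final oxidation level.
- Against it here: decarbonylation of the α-branched acyl radical and 5-exo closure compete. A5 then needs reduction of the C25 ketone in the presence of the more accessible C29 ketone, with hydride delivered from the more hindered side. A6 itself needs the C24 and C31 centres and the spiro ether.
- Comparison: it is better on the endgame, with one closure and one reduction against eight steps in the chosen plan, and equal on control of C27. It is worse on the ketone differentiation and on the length of the route to A6, which would have to pass through chemistry like that of alternative 2.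

Key step: step 23

Remark: atoms carry the locants of the target throughout. Compounds 33 and 34 were checked centre by centre against 42; all retained centres agree and 34 differs only at C5, so no structure needed correction.

Remark: (R)-carvone is used because its carbonyl carbon is mapped onto C24; with this mapping C27 has the required configuration and the free C24 hydroxyl and the C25 silyl ether arise without selective protection.

Remark: the (S,S)-controller is written in step 13 and its sense of induction is assumed from the accepted chair model of the boron-enolate rearrangement; the antipodal controller is equally accessible if the opposite enantiomer of 21 should form.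

**Steps**

Step 1
Reactants: 1 (R)-carvone
Product: 3 (5S,6S)-6-hydroxy-2-methyl-5-(prop-1-en-2-yl)cyclohex-2-en-1-one (C25 hydroxyl trans to the isopropenyl group), via lithium dienolate 2 (not isolated)
Conditions: LiN(iPr)2, THF, −78 °C; then 2-(phenylsulfonyl)-3-phenyloxaziridine, −78 °C
Reagents that add atoms: 2-(phenylsulfonyl)-3-phenyloxaziridine, O=S(=O)(c1ccccc1)N1OC1c1ccccc1
Why: Kinetic deprotonation at the α′-CH2 (C25) gives the cross-conjugated dienolate and oxygen transfer occurs on the face opposite to the neighbouring isopropenyl group (enolate α-hydroxylation), so the trans ketol should predominate; C25 is corrected in step 3.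

Step 2
Reactants: 3 (5S,6S)-6-hydroxy-2-methyl-5-(prop-1-en-2-yl)cyclohex-2-en-1-one
Product: 4 (5S,6S)-6-[(tert-butyldimethylsilyl)oxy]-2-methyl-5-(prop-1-en-2-yl)cyclohex-2-en-1-one
Conditions: TBSOTf, 2,6-lutidine, CH2Cl2, −78 → 0 °C
Reagents that add atoms: tert-butyldimethylsilyl triflate, CC(C)(C)[Si](C)(C)OS(=O)(=O)C(F)(F)F
Why: A silyl triflate with a hindered pyridine base silylates the secondary ketol without enolising it (silyl ether formation).

Step 3
Reactants: 4 (5S,6S)-6-[(tert-butyldimethylsilyl)oxy]-2-methyl-5-(prop-1-en-2-yl)cyclohex-2-en-1-one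
Product: 6 (5S,6R)-6-[(tert-butyldimethylsilyl)oxy]-2-methyl-5-(prop-1-en-2-yl)cyclohex-2-en-1-one (silyloxy group cis to the isopropenyl group), via lithium enolate 5 (not isolated)
Conditions: LiN(iPr)2, THF, −78 °C; then 2,6-di-tert-butyl-4-methylphenol, −78 °C
Reagents that add atoms: none
Why: Deprotonation at C25 gives a planar enolate, and kinetic protonation by a bulky phenol should occur on the face remote from the adjacent isopropenyl group, the same facial preference that places electrophiles trans in alkylations of 6-substituted carvone enolates, so the silyloxy group ends cis to the C27 substituent (enolate epimerisation).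

Step 4
Reactants: 6 (5S,6R)-6-[(tert-butyldimethylsilyl)oxy]-2-methyl-5-(prop-1-en-2-yl)cyclohex-2-en-1-one
Product: 7 (1S,5S,6R)-6-[(tert-butyldimethylsilyl)oxy]-2-methyl-5-(prop-1-en-2-yl)cyclohex-2-en-1-ol (C24 hydroxyl, C25 silyloxy and C27 isopropenyl all cis)
Conditions: NaBH4, CeCl3·7H2O, MeOH, −78 °C
Reagents that add atoms: none
Why: Luche reduction gives clean 1,2-reduction of the enone; hydride should add anti to the pseudo-axial C25 silyloxy group, so the C24 hydroxyl becomes cis to the C25 oxygen and to the C27 isopropenyl group.

Step 5
Reactants: 7 (1S,5S,6R)-6-[(tert-butyldimethylsilyl)oxy]-2-methyl-5-(prop-1-en-2-yl)cyclohex-2-en-1-ol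
Product: 8 syn-epoxy alcohol (C29–C31 epoxide on the face of the C24 hydroxyl; C25 silyl ether; isopropenyl intact)
Conditions: VO(acac)2 (cat.), t-BuOOH, CH2Cl2, 0 °C → rt
Reagents that add atoms: tert-butyl hydroperoxide, CC(C)(C)OO
Why: Hydroxyl-directed vanadium-catalysed epoxidation is selective for the allylic-alcohol double bond over the isopropenyl group and delivers oxygen syn to the C24 hydroxyl.

Step 6
Reactants: 8 syn-epoxy alcohol
Product: 9 C24,C29-diol (both hydroxyls, the C31 methyl, the C25 silyloxy group and the C27 isopropenyl group on the same face)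
Conditions: Cp2TiCl2, Zn, THF, rt; 1,4-cyclohexadiene, then 8, rt; 1 M HCl
Reagents that add atoms: none
Why: Single-electron opening of the 2,3-epoxy alcohol by trivalent titanium cleaves the C31–O bond to the tertiary radical and leaves oxygen on C29; hydrogen-atom transfer from 1,4-cyclohexadiene should come from the face free of the C24, C25 and C27 substituents, placing the C31 methyl cis to the C24 hydroxyl (titanocene-mediated reductive epoxide opening to a 2-methyl-1,3-diol).

Step 7
Reactants: 9 C24,C29-diol
Product: 10 C29 acetate with inverted C29 (acetoxy trans to the C27 isopropenyl group; free C24 hydroxyl; C25 silyl ether)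
Conditions: PPh3, DIAD, AcOH, THF, 0 °C → rt
Reagents that add atoms: acetic acid, CC(O)=O
Why: Mitsunobu esterification engages the less hindered equatorial C29 hydroxyl (C24 is flanked by the silyloxy and methyl-bearing carbons) and inverts it, so the acetate becomes trans to the C24 hydroxyl and equatorial in the chair needed for step 23.

Step 8
Reactants: 10 C29 acetate with free C24 hydroxyl
Product: 11 C24 triethylsilyl ether of 10
Conditions: TESOTf, 2,6-lutidine, CH2Cl2, −78 °C
Reagents that add atoms: triethylsilyl triflate, CC[Si](CC)(CC)OS(=O)(=O)C(F)(F)F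
Why: A temporary silyl ether masks the C24 hydroxyl so that the strong base of step 10 cannot cause 1,2-silyl migration from C25 or O-sulfonylation.

Step 9
Reactants: 11 C24 triethylsilyl ether
Product: 13 methyl ketone (acetyl group on C27; C10 carbonyl), via secondary ozonide 12 (not isolated)
Conditions: O3, CH2Cl2, −78 °C; then Me2S, −78 °C → rt
Reagents that add atoms: ozone, [O-][O+]=O
Why: The isopropenyl group is now the only alkene, so ozonolysis with reductive work-up gives the methyl ketone; the neutral conditions protect the epimerisable C27 centre.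

Step 10
Reactants: 13 methyl ketone
Product: 15 enol triflate (1-(trifluoromethylsulfonyloxy)vinyl group on C27), via potassium enolate 14 (not isolated)
Conditions: KN(SiMe3)2, THF, −78 °C; then PhNTf2, −78 → −20 °C
Reagents that add atoms: N-phenylbis(trifluoromethanesulfonimide), O=S(=O)(N(c1ccccc1)S(=O)(=O)C(F)(F)F)C(F)(F)F
Why: Kinetic deprotonation at the methyl group and O-sulfonylation give the terminal enol triflate whose CH2 becomes C9; the low temperature avoids enolisation toward C27 and attack on the acetate.

Step 11
Reactants: 16 β-cyclocitral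
Product: 17 β-cyclogeraniol ((2,6,6-trimethylcyclohex-1-en-1-yl)methanol)
Conditions: NaBH4, MeOH, 0 °C
Reagents that add atoms: none
Why: Borohydride 1,2-reduction of the hindered enal gives the primary allylic alcohol.

Step 12
Reactants: 17 β-cyclogeraniol; 18 4-(benzyloxy)butanoic acid
Product: 19 (2,6,6-trimethylcyclohex-1-en-1-yl)methyl 4-(benzyloxy)butanoate
Conditions: DCC, DMAP (cat.), CH2Cl2, 0 °C → rt
Reagents that add atoms: none
Why: Steglich esterification of the primary allylic alcohol; the γ-benzyloxy chain supplies C11 and C12 and cannot undergo β-elimination on enolisation.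

Step 13
Reactants: 19 (2,6,6-trimethylcyclohex-1-en-1-yl)methyl 4-(benzyloxy)butanoate
Product: 21 (2S)-4-(benzyloxy)-2-[(1S)-1,3,3-trimethyl-2-methylidenecyclohexyl]butanoic acid, via Z(O)-boron enolate 20 (not isolated)
Conditions: (4S,5S)-2-bromo-1,3-bis[3,5-bis(trifluoromethyl)phenylsulfonyl]-4,5-diphenyl-1,3,2-diazaborolidine, iPr2NEt, CH2Cl2, −78 °C → rt; aqueous work-up
Reagents that add atoms: none
Why: Soft enolisation with iPr2NEt in CH2Cl2 should give the Z(O)-boron enolate (C12 chain cis to O–B), which rearranges through a chair [3,3] transition state with the chain pseudo-equatorial, forming C13–C14 and setting quaternary C14 and tertiary C13 in the relative configuration of the target, while the C2-symmetric sulfonamide ligand selects the enantiotopic face (enantioselective boron Ireland–Claisen rearrangement).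

Step 14
Reactants: 21 (2S)-4-(benzyloxy)-2-[(1S)-1,3,3-trimethyl-2-methylidenecyclohexyl]butanoic acid
Product: 22 methyl ketone (C7 acetyl group on C13; exocyclic C22=C5 alkene; C11 benzyl ether)
Conditions: MeLi (3 equiv), Et2O, 0 °C → rt; H2O
Reagents that add atoms: methyllithium, [Li]C
Why: Methyllithium adds to the lithium carboxylate to give a stable gem-diolate that releases the methyl ketone only on hydrolysis, which introduces C8 without an enolisable intermediate at C13.

Step 15
Reactants: 22 methyl ketone
Product: 24 diol (C5 primary alcohol with C22–H anti to the C15 methyl; C7 secondary alcohol as an epimer mixture), via alkylborane–alkoxyborane adduct 23 (not isolated)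
Conditions: BH3·THF (excess), THF, 0 °C → rt; then NaOH, H2O2, 0 °C → rt
Reagents that add atoms: hydrogen peroxide, OO
Why: Borane adds to the only alkene from the face opposite to the axial C15 methyl and the axial C19 methyl, placing hydrogen on C22 anti to C15 and boron on C5 (hydroboration–oxidation); the ketone is reduced at the same time and restored in step 16.

Step 16
Reactants: 24 diol
Product: 25 keto aldehyde (C5 aldehyde; C7 methyl ketone)
Conditions: Dess–Martin periodinane, NaHCO3, CH2Cl2, 0 °C → rt
Reagents that add atoms: none
Why: Dess–Martin oxidation converts both alcohols under buffered conditions that do not epimerise C22 or C13.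

Step 17
Reactants: 25 keto aldehyde
Product: 26 C5 dioxolane acetal with intact C7 methyl ketone
Conditions: TMSOCH2CH2OTMS, TMSOTf (cat.), CH2Cl2, −78 °C
Reagents that add atoms: 1,2-bis(trimethylsilyloxy)ethane, C[Si](C)(C)OCCO[Si](C)(C)C
Why: Silyl-transfer acetalisation at low temperature is strongly aldehyde-selective, so the C5 aldehyde should form the dioxolane while the methyl ketone stays free and neither C22 nor C13 is epimerised.

Step 18
Reactants: 26 C5 dioxolane acetal with C7 methyl ketone
Product: 27 C5 dioxolane acetal with isopropenyl group on C13 and C11 benzyl ether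
Conditions: Cp2TiMe2, toluene–THF, 65 °C
Reagents that add atoms: dimethyltitanocene, C[Ti](C)(C1C=CC=C1)C1C=CC=C1
Why: Petasis methylenation is non-basic and tolerates acetals, so the hindered enolisable C7 ketone is converted into the isopropenyl group (C6) without loss of the C13 configuration.

Step 19
Reactants: 27 isopropenyl acetal benzyl ether
Product: 28 primary alcohol at C11
Conditions: lithium 4,4′-di-tert-butylbiphenylide, THF, −78 °C
Reagents that add atoms: none
Why: Reductive debenzylation by an arene radical anion removes the benzyl ether without touching the 1,1-disubstituted alkene or the acetal, where hydrogenolysis could not be used.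

Step 20
Reactants: 28 primary alcohol at C11
Product: 29 primary iodide at C11 (ring A acetal; isopropenyl on C13)
Conditions: I2, PPh3, imidazole, CH2Cl2, 0 °C → rt
Reagents that add atoms: iodine, II
Why: Appel-type iodination of the primary alcohol; imidazole buffers the medium and protects the acetal.

Step 21
Reactants: 29 primary iodide at C11; 15 enol triflate
Product: 32 coupled diene (C10–C11 bond; C24 triethylsilyl ether; C25 tert-butyldimethylsilyl ether; C29 acetate), via alkyllithium 30 (not isolated), via lithium borinate 31 (not isolated)
Conditions: t-BuLi, Et2O, −78 °C; 9-methoxy-9-borabicyclo[3.3.1]nonane, THF, −78 °C → rt; then 15, Pd(dppf)Cl2 (cat.), AsPh3, K3PO4, DMF–H2O, rt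
Reagents that add atoms: none
Why: Lithium–iodine exchange and capture by the methoxyborane give a borinate that transfers its primary alkyl group to palladium after oxidative addition of the enol triflate to zerovalent palladium, and reductive elimination forms C10–C11 with the 1,1-disubstituted alkene already in place (B-alkyl Suzuki–Miyaura coupling); the method tolerates acetate, silyl ethers and acetal.

Step 22
Reactants: 32 coupled diene with C24 triethylsilyl ether
Product: 33 cyclisation precursor (ring A dioxolane; isopropenyl on C13; C10=C9 methylene; free C24 hydroxyl; C25 silyl ether; C29 acetate)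
Conditions: HF·pyridine, pyridine, THF, 0 °C
Reagents that add atoms: none
Why: Buffered fluoride removes the triethylsilyl ether much faster than the tert-butyldimethylsilyl ether and leaves the acetal and the acetate intact.

Step 23
Reactants: 33 cyclisation precursor
Product: 34 pentacycle with equatorial C5 2-hydroxyethyl ether, C25 silyl ether and C29 acetate
Conditions: SnCl4, CH2Cl2, −78 °C; aq. NaHCO3
Reagents that add atoms: none
Why: SnCl4 binds one dioxolane oxygen and opens the acetal to an (E)-oxocarbenium ion at C5, which is attacked by the methylene carbon C6 of the isopropenyl group; the tertiary C7 cation is then attacked by the methylene carbon C9, and the tertiary C10 cation is captured by the C24 hydroxyl, with the proton ending on the tin-bound alkoxide. The closest known reaction type is the acetal-initiated cation–olefin polycyclisation terminated by a hydroxyl group. Ring B closes 6-endo through a chair and ring C closes 6-endo through a second chair, trans-fused because the C12 tether is equatorial on C13; the oxolane closes as a five-membered capture of the cation by oxygen. C5 takes its alkoxy group equatorial because the oxocarbenium substituent avoids the axial C15 methyl in the chair anchored by C22 and C14. C7 is set by anti addition across C6=C7, which leaves the C8 methyl axial. C10 takes O23 axial and C27 equatorial, since an axial C27 would clash with the axial C8 methyl. Unlike a Lewis-acid-complexed aldehyde, the oxocarbenium ion has no metal alkoxide to accept an allylic hydrogen, so ene-type diversion is not available and the cascade needs only that proton loss be slower than capture, which the low temperature and all-tertiary cations favour. Only the C24 oxygen can reach C10 through a five-membered ring, because the C29 acetate is trans to the side chain and the C25 oxygen would give a four-membered ring.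

Step 24
Reactants: 34 pentacycle with 2-hydroxyethyl ether
Product: 35 2-iodoethyl ether at C5
Conditions: I2, PPh3, imidazole, CH2Cl2, rt
Reagents that add atoms: iodine, II
Why: Appel-type iodination of the only free (primary) alcohol prepares the ether for reductive cleavage.

Step 25
Reactants: 35 2-iodoethyl ether at C5
Product: 36 equatorial C5 alcohol
Conditions: Zn, NH4Cl, EtOH, 70 °C
Reagents that add atoms: none
Why: Zinc inserts into the C–I bond and β-elimination expels the C5 alkoxide with loss of ethylene (reductive fragmentation of a β-iodo ether); acetate and silyl ether are inert.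

Step 26
Reactants: 36 equatorial C5 alcohol
Product: 37 C5 ketone
Conditions: Dess–Martin periodinane, NaHCO3, CH2Cl2, rt
Reagents that add atoms: none
Why: Dess–Martin oxidation of the secondary alcohol; C22 next to the new ketone is already in the stable trans-fused arrangement.

Step 27
Reactants: 37 C5 ketone
Product: 38 axial C5 alcohol
Conditions: NaBH4, MeOH–THF, 0 °C
Reagents that add atoms: none
Why: Hydride approaches the C5 ketone from the α face because the β face is screened by the syn-axial C8 and C15 methyls, giving the axial β alcohol; the C29 acetate survives borohydride.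

Step 28
Reactants: 38 axial C5 alcohol
Product: 39 C5,C29-diacetate with C25 silyl ether
Conditions: Ac2O, DMAP, pyridine, 60 °C
Reagents that add atoms: acetic anhydride, CC(=O)OC(C)=O
Why: Nucleophile-catalysed acetylation under forcing conditions is needed for an axial alcohol flanked by two syn-axial methyl groups.

Step 29
Reactants: 39 C5,C29-diacetate
Product: 40 C29 alcohol with C5 acetate retained
Conditions: K2CO3, MeOH, 0 °C → rt
Reagents that add atoms: none
Why: Base-mediated transesterification removes the exposed equatorial C29 acetate far faster than the buried axial C5 acetate.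

Step 30
Reactants: 40 C29 alcohol
Product: 41 C29 ketone with C25 silyl ether
Conditions: Dess–Martin periodinane, NaHCO3, CH2Cl2, rt
Reagents that add atoms: none
Why: Buffered Dess–Martin oxidation avoids epimerisation of C31, whose methyl is already equatorial, and β-elimination of O23 cannot occur because it would need a bridgehead alkene.

Step 31
Reactants: 41 C29 ketone with C25 silyl ether
Product: 42 target CNP0188572.2
Conditions: HF·pyridine, THF, 0 °C → rt
Reagents that add atoms: none
Why: Fluoride in a buffered acidic medium cleaves the silyl ether without acyl migration or enolisation of the C29 ketone.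

**Compound list**

1 | (R)-carvone | CC(=C)[C@@H]1CC=C(C)C(=O)C1 | starting material
2 | lithium cross-conjugated dienolate of 1 | CC(=C)[C@@H]1CC=C(C)C(O[Li])=C1 | intermediate (not isolated)
3 | (5S,6S)-6-hydroxy-2-methyl-5-(prop-1-en-2-yl)cyclohex-2-en-1-one | CC(=C)[C@@H]1CC=C(C)C(=O)[C@H]1O | intermediate
4 | (5S,6S)-6-[(tert-butyldimethylsilyl)oxy]-2-methyl-5-(prop-1-en-2-yl)cyclohex-2-en-1-one | CC(=C)[C@@H]1CC=C(C)C(=O)[C@H]1O[Si](C)(C)C(C)(C)C | intermediate
5 | lithium enolate of 4 (C24=C25) | CC(=C)[C@@H]1CC=C(C)C(O[Li])=C1O[Si](C)(C)C(C)(C)C | intermediate (not isolated)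
6 | (5S,6R)-6-[(tert-butyldimethylsilyl)oxy]-2-methyl-5-(prop-1-en-2-yl)cyclohex-2-en-1-one | CC(=C)[C@@H]1CC=C(C)C(=O)[C@@H]1O[Si](C)(C)C(C)(C)C | intermediate
7 | (1S,5S,6R)-6-[(tert-butyldimethylsilyl)oxy]-2-methyl-5-(prop-1-en-2-yl)cyclohex-2-en-1-ol (all-cis) | CC(=C)[C@@H]1CC=C(C)[C@H](O)[C@@H]1O[Si](C)(C)C(C)(C)C | intermediate
8 | syn-epoxy alcohol (C29–C31 epoxide cis to C24–OH, C25–OTBS and isopropenyl) | CC(=C)[C@@H]1C[C@@H]2O[C@]2(C)[C@H](O)[C@@H]1O[Si](C)(C)C(C)(C)C | intermediate
9 | C24,C29-diol (C29–OH, C31–Me, C24–OH, C25–OTBS and isopropenyl all cis) | CC(=C)[C@@H]1C[C@H](O)[C@H](C)[C@H](O)[C@@H]1O[Si](C)(C)C(C)(C)C | intermediate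
10 | C29 acetate (acetoxy trans to isopropenyl; free C24–OH; C25–OTBS) | CC(=C)[C@@H]1C[C@@H](OC(C)=O)[C@H](C)[C@H](O)[C@@H]1O[Si](C)(C)C(C)(C)C | intermediate
11 | C24 triethylsilyl ether of 10 | CC(=C)[C@@H]1C[C@@H](OC(C)=O)[C@H](C)[C@H](O[Si](CC)(CC)CC)[C@@H]1O[Si](C)(C)C(C)(C)C | intermediate
12 | secondary ozonide of 11 (3-methyl-1,2,4-trioxolan-3-yl on C27) | CC1(OOCO1)[C@@H]1C[C@@H](OC(C)=O)[C@H](C)[C@H](O[Si](CC)(CC)CC)[C@@H]1O[Si](C)(C)C(C)(C)C | intermediate (not isolated)
13 | methyl ketone (acetyl on C27) | CC(=O)[C@@H]1C[C@@H](OC(C)=O)[C@H](C)[C@H](O[Si](CC)(CC)CC)[C@@H]1O[Si](C)(C)C(C)(C)C | intermediate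
14 | potassium enolate of 13 (terminal) | C=C(O[K])[C@@H]1C[C@@H](OC(C)=O)[C@H](C)[C@H](O[Si](CC)(CC)CC)[C@@H]1O[Si](C)(C)C(C)(C)C | intermediate (not isolated)
15 | enol triflate (1-(triflyloxy)vinyl on C27) | C=C(OS(=O)(=O)C(F)(F)F)[C@@H]1C[C@@H](OC(C)=O)[C@H](C)[C@H](O[Si](CC)(CC)CC)[C@@H]1O[Si](C)(C)C(C)(C)C | intermediate
16 | β-cyclocitral | CC1=C(C=O)C(C)(C)CCC1 | starting material
17 | β-cyclogeraniol | CC1=C(CO)C(C)(C)CCC1 | intermediate
18 | 4-(benzyloxy)butanoic acid | OC(=O)CCCOCc1ccccc1 | starting material
19 | (2,6,6-trimethylcyclohex-1-en-1-yl)methyl 4-(benzyloxy)butanoate | CC1=C(COC(=O)CCCOCc2ccccc2)C(C)(C)CCC1 | intermediate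
20 | Z(O)-boron enolate of 19 bearing the (4S,5S)-diazaborolidine | CC1=C(CO/C(=C/CCOCc2ccccc2)OB2N(S(=O)(=O)c3cc(C(F)(F)F)cc(C(F)(F)F)c3)[C@@H](c3ccccc3)[C@H](c3ccccc3)N2S(=O)(=O)c2cc(C(F)(F)F)cc(C(F)(F)F)c2)C(C)(C)CCC1 | intermediate (not isolated)
21 | (2S)-4-(benzyloxy)-2-[(1S)-1,3,3-trimethyl-2-methylidenecyclohexyl]butanoic acid | C=C1C(C)(C)CCC[C@@]1(C)[C@H](CCOCc1ccccc1)C(O)=O | intermediate
22 | methyl ketone (C7 acetyl on C13; C22=C5 methylidene; C11 benzyl ether) | C=C1C(C)(C)CCC[C@@]1(C)[C@H](CCOCc1ccccc1)C(C)=O | intermediate
23 | alkylborane–alkoxyborane adduct (C5–BH2; C7–O–BH2) | [BH2]C[C@@H]1C(C)(C)CCC[C@@]1(C)[C@H](CCOCc1ccccc1)C(C)O[BH2] | intermediate (not isolated)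
24 | diol (C5–OH primary; C7–OH secondary, epimer mixture; C22–H anti to C15) | OC[C@@H]1C(C)(C)CCC[C@@]1(C)[C@H](CCOCc1ccccc1)C(C)O | intermediate
25 | keto aldehyde (C5 aldehyde; C7 methyl ketone) | O=C[C@@H]1C(C)(C)CCC[C@@]1(C)[C@H](CCOCc1ccccc1)C(C)=O | intermediate
26 | C5 dioxolane acetal with C7 methyl ketone | O1CCOC1[C@@H]1C(C)(C)CCC[C@@]1(C)[C@H](CCOCc1ccccc1)C(C)=O | intermediate
27 | C5 dioxolane acetal with isopropenyl on C13 and C11 benzyl ether | O1CCOC1[C@@H]1C(C)(C)CCC[C@@]1(C)[C@H](CCOCc1ccccc1)C(C)=C | intermediate
28 | C11 primary alcohol | O1CCOC1[C@@H]1C(C)(C)CCC[C@@]1(C)[C@H](CCO)C(C)=C | intermediate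
29 | C11 primary iodide | O1CCOC1[C@@H]1C(C)(C)CCC[C@@]1(C)[C@H](CCI)C(C)=C | intermediate
30 | C11 alkyllithium | O1CCOC1[C@@H]1C(C)(C)CCC[C@@]1(C)[C@H](CC[Li])C(C)=C | intermediate (not isolated)
31 | lithium B-alkyl-B-methoxy-9-borabicyclo[3.3.1]nonane borinate | O1CCOC1[C@@H]1C(C)(C)CCC[C@@]1(C)[C@H](CC[B-]2(OC)C3CCCC2CCC3)C(C)=C.[Li+] | intermediate (not isolated)
32 | coupled diene with C24 triethylsilyl ether | O1CCOC1[C@@H]1C(C)(C)CCC[C@@]1(C)[C@H](CCC(=C)[C@@H]1C[C@@H](OC(C)=O)[C@H](C)[C@H](O[Si](CC)(CC)CC)[C@@H]1O[Si](C)(C)C(C)(C)C)C(C)=C | intermediate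
33 | cyclisation precursor (free C24–OH) | O1CCOC1[C@@H]1C(C)(C)CCC[C@@]1(C)[C@H](CCC(=C)[C@@H]1C[C@@H](OC(C)=O)[C@H](C)[C@H](O)[C@@H]1O[Si](C)(C)C(C)(C)C)C(C)=C | intermediate
34 | pentacycle with equatorial C5 2-hydroxyethyl ether | OCCO[C@@H]1C[C@]2(C)C[C@]3(CC[C@H]2[C@]2(C)CCCC(C)(C)[C@@H]12)O[C@@H]1[C@H](O[Si](C)(C)C(C)(C)C)[C@H]3C[C@@H](OC(C)=O)[C@@H]1C | intermediate
35 | C5 2-iodoethyl ether | ICCO[C@@H]1C[C@]2(C)C[C@]3(CC[C@H]2[C@]2(C)CCCC(C)(C)[C@@H]12)O[C@@H]1[C@H](O[Si](C)(C)C(C)(C)C)[C@H]3C[C@@H](OC(C)=O)[C@@H]1C | intermediate
36 | equatorial C5 alcohol | O[C@@H]1C[C@]2(C)C[C@]3(CC[C@H]2[C@]2(C)CCCC(C)(C)[C@@H]12)O[C@@H]1[C@H](O[Si](C)(C)C(C)(C)C)[C@H]3C[C@@H](OC(C)=O)[C@@H]1C | intermediate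
37 | C5 ketone | O=C1C[C@]2(C)C[C@]3(CC[C@H]2[C@]2(C)CCCC(C)(C)[C@@H]12)O[C@@H]1[C@H](O[Si](C)(C)C(C)(C)C)[C@H]3C[C@@H](OC(C)=O)[C@@H]1C | intermediate
38 | axial C5 alcohol | O[C@H]1C[C@]2(C)C[C@]3(CC[C@H]2[C@]2(C)CCCC(C)(C)[C@@H]12)O[C@@H]1[C@H](O[Si](C)(C)C(C)(C)C)[C@H]3C[C@@H](OC(C)=O)[C@@H]1C | intermediate
39 | C5,C29-diacetate | CC(=O)O[C@H]1C[C@]2(C)C[C@]3(CC[C@H]2[C@]2(C)CCCC(C)(C)[C@@H]12)O[C@@H]1[C@H](O[Si](C)(C)C(C)(C)C)[C@H]3C[C@@H](OC(C)=O)[C@@H]1C | intermediate
40 | C29 alcohol with C5 acetate | CC(=O)O[C@H]1C[C@]2(C)C[C@]3(CC[C@H]2[C@]2(C)CCCC(C)(C)[C@@H]12)O[C@@H]1[C@H](O[Si](C)(C)C(C)(C)C)[C@H]3C[C@@H](O)[C@@H]1C | intermediate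
41 | C29 ketone with C25 silyl ether | CC(=O)O[C@H]1C[C@]2(C)C[C@]3(CC[C@H]2[C@]2(C)CCCC(C)(C)[C@@H]12)O[C@@H]1[C@H](O[Si](C)(C)C(C)(C)C)[C@H]3CC(=O)[C@@H]1C | intermediate
42 | CNP0188572.2 | CC(=O)O[C@H]1C[C@]2(C)C[C@]3(CC[C@H]2[C@]2(C)CCCC(C)(C)[C@@H]12)O[C@@H]1[C@H](O)[C@H]3CC(=O)[C@@H]1C | target

**Step count and risk**

Total step count: 31 (steps 1–10 for the carvone-derived half, steps 11–20 for the ring A half, steps 21–31 after the union).

Longest linear sequence: 21 steps (1 to 42 through steps 1–10 and 21–31; the sequence from 16 through steps 11–20 and 21–31 has the same length).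

Least certain steps:

Step 23 (key step). The cascade may stop early by loss of a proton from the C10 cation, or by chloride capture, before the C24 hydroxyl reaches C10. The silyl ether may also be lost under the Lewis acid. Fallback: set out from 33 and accept the interrupted cascade. Brief exposure to the Lewis acid should give the tricyclic alkene with rings B and C closed, a C10=C11 double bond and a free C24 hydroxyl F1. The oxolane is then closed in a separate operation by intramolecular oxymercuration with Hg(OCOCF3)2 and demercuration with NaBH4. Markovnikov delivery of O23 to C10 with trans-diaxial opening should place the C–O bond axial, and the route is rejoined at 34.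

Step 13. The hindered tetrasubstituted allyl unit may rearrange slowly, which would allow erosion of enolate geometry or decomposition of the boron enolate. Facial discrimination by the controller may be incomplete, and a boat transition state would give the C13 epimer. Fallback: set out from 19 and run the achiral variant. LiN(iPr)2 in THF–DMPU with Me3SiCl gives the trimethylsilyl ketene acetal of the same Z(O) geometry F2, which on warming rearranges to the racemic acid of the correct relative configuration F3. F3 is resolved by crystallisation of the 1-phenylethylammonium salt of the (2S,1′S) acid F4, using the amine of the handedness that deposits this isomer, and acidification returns 21.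

Step 3. Protonation of the enolate may show poor facial selectivity. The silyl group may migrate from O25 to the enolate oxygen, or deprotonation may occur at the γ-position instead. Fallback: set out from 3 and invert C25 by oxidation and reduction.
- Luche reduction gives the trans-diol F5.
- Selective silylation of the less hindered allylic C24 hydroxyl (TESCl, imidazole) gives the mono-triethylsilyl ether F6.
- Dess–Martin oxidation gives the C25 ketone F7.
- LiBH(s-Bu)3 delivers hydride anti to the C24 and C27 substituents and gives the all-cis alcohol F8.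
- TBSOTf gives the bis-silyl ether F9.
- PPTS in MeOH removes the triethylsilyl group and rejoins the route at 7.

Step 6 (and with it step 7). Hydrogen-atom transfer to the planar C31 radical may show poor facial selectivity, or β-elimination may give an allylic alcohol. The Mitsunobu inversion may then suffer from elimination. Fallback: set out from 7 and set C29 and C31 by syn hydroboration after masking the isopropenyl group.
- OsO4 (cat.) with N-methylmorpholine N-oxide should dihydroxylate the unhindered isopropenyl group to the side-chain triol F10.
- BH3·SMe2 followed by NaBO3 adds anti to the C24, C25 and C27 substituents and gives the pentaol with C29–OH trans to the chain and C31–Me cis to C24–OH F11.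
- NaIO4 cleaves the side-chain diol to the methyl ketone diol F12.
- Ac2O in pyridine acetylates the less hindered C29 hydroxyl to the keto acetate F13.
- TESCl with imidazole rejoins the route at 13.

Step 17. The C7 methyl ketone may be ketalised in competition with the very hindered C5 aldehyde, or acid may promote an intramolecular aldol between the two carbonyls. Fallback: set out from 21 and carry C7 as an amide until the acetal is in place.
- EDC with MeNHOMe·HCl gives the N-methoxy-N-methylamide F14.
- BH3·THF followed by NaBO3 gives the C5 alcohol F15.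
- Dess–Martin oxidation gives the aldehyde amide F16.
- The same silyl-transfer acetalisation, now without a competing ketone, gives the acetal amide F17.
- MeMgBr (Weinreb ketone synthesis) returns 26.

**Further compounds**

F1 | step 23 | tricyclic alkene (rings B and C closed, C10=C11, free C24–OH, C5 2-hydroxyethyl ether) | OCCO[C@@H]1C[C@]2(C)CC(=CC[C@H]2[C@]2(C)CCCC(C)(C)[C@@H]12)[C@@H]1C[C@@H](OC(C)=O)[C@H](C)[C@H](O)[C@@H]1O[Si](C)(C)C(C)(C)C
F2 | step 13 | trimethylsilyl ketene acetal of 19 (chain cis to OSiMe3) | CC1=C(CO/C(=C/CCOCc2ccccc2)O[Si](C)(C)C)C(C)(C)CCC1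
F3 | step 13 | racemic 4-(benzyloxy)-2-(1,3,3-trimethyl-2-methylidenecyclohexyl)butanoic acid (2S,1′S and 2R,1′R) | C=C1C(C)(C)CCC[C@@]1(C)[C@H](CCOCc1ccccc1)C(O)=O.C=C1C(C)(C)CCC[C@]1(C)[C@@H](CCOCc1ccccc1)C(O)=O
F4 | step 13 | 1-phenylethylammonium salt of 21 (one amine enantiomer, its configuration not encoded in the SMILES) | C=C1C(C)(C)CCC[C@@]1(C)[C@H](CCOCc1ccccc1)C([O-])=O.CC([NH3+])c1ccccc1
F5 | step 3 | trans-diol (C24–OH cis, C25–OH trans to isopropenyl) | CC(=C)[C@@H]1CC=C(C)[C@H](O)[C@H]1O
F6 | step 3 | C24 triethylsilyl ether of F5 | CC(=C)[C@@H]1CC=C(C)[C@H](O[Si](CC)(CC)CC)[C@H]1O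
F7 | step 3 | C25 ketone with C24 triethylsilyl ether | CC(=C)[C@@H]1CC=C(C)[C@H](O[Si](CC)(CC)CC)C1=O
F8 | step 3 | all-cis C25 alcohol with C24 triethylsilyl ether | CC(=C)[C@@H]1CC=C(C)[C@H](O[Si](CC)(CC)CC)[C@@H]1O
F9 | step 3 | C24 triethylsilyl, C25 tert-butyldimethylsilyl bis-ether | CC(=C)[C@@H]1CC=C(C)[C@H](O[Si](CC)(CC)CC)[C@@H]1O[Si](C)(C)C(C)(C)C
F10 | step 6 | side-chain triol (1,2-dihydroxypropan-2-yl on C27; ring alkene intact) | CC(O)(CO)[C@@H]1CC=C(C)[C@H](O)[C@@H]1O[Si](C)(C)C(C)(C)C
F11 | step 6 | pentaol after hydroboration (C29–OH trans to the chain, C31–Me cis to C24–OH) | CC(O)(CO)[C@@H]1C[C@@H](O)[C@H](C)[C@H](O)[C@@H]1O[Si](C)(C)C(C)(C)C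
F12 | step 6 | methyl ketone diol | CC(=O)[C@@H]1C[C@@H](O)[C@H](C)[C@H](O)[C@@H]1O[Si](C)(C)C(C)(C)C
F13 | step 6 | methyl ketone C29 acetate with free C24–OH | CC(=O)[C@@H]1C[C@@H](OC(C)=O)[C@H](C)[C@H](O)[C@@H]1O[Si](C)(C)C(C)(C)C
F14 | step 17 | N-methoxy-N-methylamide of 21 | C=C1C(C)(C)CCC[C@@]1(C)[C@H](CCOCc1ccccc1)C(=O)N(C)OC
F15 | step 17 | C5 alcohol amide | OC[C@@H]1C(C)(C)CCC[C@@]1(C)[C@H](CCOCc1ccccc1)C(=O)N(C)OC
F16 | step 17 | C5 aldehyde amide | O=C[C@@H]1C(C)(C)CCC[C@@]1(C)[C@H](CCOCc1ccccc1)C(=O)N(C)OC
F17 | step 17 | C5 dioxolane amide | O1CCOC1[C@@H]1C(C)(C)CCC[C@@]1(C)[C@H](CCOCc1ccccc1)C(=O)N(C)OC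
A1 | alternative 1 | tricyclic C5,C10-diketone (rings A, B, C) | O=C1C[C@]2(C)CC(=O)CC[C@H]2[C@]2(C)CCCC(C)(C)[C@@H]12
A2 | alternative 1 | bicyclic C5,C10-diketone with 4-methylpent-3-enyl chain on C14 | O=C1C[C@]2(C)CC(=O)CC[C@H]2[C@](C)(CCC=C(C)C)C1
A3 | alternative 2 | spiro oxolan-3-one with but-3-en-2-yl group on C24 and C5 silyl ether | CC(C)(C)[Si](C)(C)O[C@H]1C[C@]2(C)C[C@]3(CC[C@H]2[C@]2(C)CCCC(C)(C)[C@@H]12)O[C@@H]([C@@H](C)C=C)C(=O)C3
A4 | alternative 2 | diazoketone with (E)-but-2-enyl ether on C10 | CC(C)(C)[Si](C)(C)O[C@H]1C[C@]2(C)C[C@](CC[C@H]2[C@]2(C)CCCC(C)(C)[C@@H]12)(OC/C=C/C)CC(=O)C=[N+]=[N-]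
A5 | alternative 3 | 25-oxo analogue of the target (C25,C29-diketone) | CC(=O)O[C@H]1C[C@]2(C)C[C@]3(CC[C@H]2[C@]2(C)CCCC(C)(C)[C@@H]12)O[C@@H]1C(=O)[C@H]3CC(=O)[C@@H]1C
A6 | alternative 3 | phenylseleno ester on the 4-methylidene-oxolan-3-one | CC(=O)O[C@H]1C[C@]2(C)C[C@]3(CC[C@H]2[C@]2(C)CCCC(C)(C)[C@@H]12)O[C@@H]([C@@H](C)C(=O)[Se]c1ccccc1)C(=O)C3=C
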